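2.60 h is the number to watch: in that time step 4, target going to over-reaction product, cuts the target standing by one power of ten. I call it the decade time of target; it is the half-life 0.78 h written in powers of ten.

the same everywhere: enzyme 10 µM
- teal: substrate 20 mM; time 3.0 h; a closed flask charged with all of it at once and left for 3.0 h
- green: substrate 20 mM; one stirred flow tank at steady state, fed with the mixture as stated, mean residence time 3.0 h
- red: substrate 20 mM (fed, over 3.00 h); time 3.0 h; a stirred flask in which substrate is dosed at a steady rate over 3.00 h without added volume, worked up at 3.0 h
- ochre: substrate 20 mM; time 3.0 h; plug flow through a tube for 3.0 h, no back-mixing

- the set-up with the highest amount of target at the outlet or at the end, in percent of the substrate put in ("none" if the first two lie within 2 percentage points) (teal / green / red / ochre / none)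
- amount of target at the outlet or at the end, in percent of the substrate put in, teal
- amount of target at the outlet or at the end, in percent of the substrate put in, green
- amount of target at the outlet or at the end, in percent of the substrate put in, red
- amount of target at the outlet or at the end, in percent of the substrate put in, ochre

- in percentages every species weighs as the substrate in it: one homo dimer counts as two
- for a step with 2 of a species take k times the square, and two of it per event
- the stated concentrations are those of everything mixed, before any reaction; amounts are the same in each set-up
- the feed brings no volume worth counting
- run time (teal): 3.0 h

    substrate + enzyme → target + enzyme, rate k1*[substrate]*[enzyme]/(1 + ([substrate]/Km1)) (Km1 = 3.45 mM, k1 = 5.12 × 10⁵ L mol⁻¹ h⁻¹)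
    2 substrate → homo dimer (k2 = 41.9 L mol⁻¹ h⁻¹)
    substrate → uncatalysed product (k3 = 0.167 h⁻¹)
    target → over-reaction product (k4 = 0.884 h⁻¹)

Ochre and red look nearly the same, with the same charge, the same enzyme and the same clock. But ochre gets its substrate at once, and red gets it steadily. Teal runs on the same clock as ochre, so I reckon it the same way.

Thin substrate falls by a power of ten in 0.435 h through the enzyme and step 3, which is shorter than the decade time. So I date ochre's target at about that moment. At the reading it is 2.56 h old, or 0.986 decades, and 10.4% of what was made survives.

Red makes its target evenly over 1.15 decades, and averaging over those ages keeps 35.0%, more than ochre keeps. At the start of ochre, substrate is used for target at 0.45 of the rate at which step 2 uses it, slower, so part of the ochre substrate leaves by step 2. How much, I leave open.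

The forecast says 6.9% for teal, 23.2% for green, 31.3% for red and 6.9% for ochre, and picks red, since dosed target “has less time to over-react”. Its red-to-ochre factor, 4.54, is an amount ratio; mine, 3.37, counts survival only.

The flasks give 6.86% for teal, 23.2% for green, 31.2% for red and 6.86% for ochre, so red leads.

One run turns the forecast's pick: with the reaction of target to over-reaction product taken away, the best set-up changes and red rises from 31.2% to 83.4%. Red thus holds 37.4% of that amount, 0.427 decades, an effective age of 1.11 h. Now ochre read at 2.0 h: at 1.50 h it stands at 25.2% target with 0.574% substrate, and the extra 0.192 decades give 16.2%. The computed flask holds 16.6%.

The constants used here were chosen freely; the result is computed.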